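**Assumption:** the SMILES contains no stereocentre, so the target is achiral and the "single enantiomer" is the compound itself. The one stereocentre that appears on the way (C2 of 7 and 8) is racemic and is erased by decarboxylation.

## Retrosynthetic overview

1. Target 9 comes from benzyl β-keto ester 7 by one-pot hydrogenolysis of all three benzyl groups and loss of CO2 from the resulting β-keto acid.
2. 7 comes from a crossed Claisen condensation that forms the ArCH–C(=O) bond: the lithium enolate of benzyl arylacetate 2 is C-acylated by icosanoyl chloride 4.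
3. 2 comes from (3,5-dihydroxyphenyl)acetic acid 1 by threefold benzylation; 4 comes from icosanoic acid 3.
4. No ring is formed: the only ring, the resorcinol arene, is bought intact.

## Route

**Step 1**
Reactants: 1 (3,5-dihydroxyphenyl)acetic acid
Product: 2 benzyl 2-[3,5-bis(benzyloxy)phenyl]acetate
Conditions: BnBr (3.5 equiv), K2CO3 (4.5 equiv), DMF, rt → 50 °C, 12 h
Reagents that add atoms: benzyl bromide, BrCc1ccccc1
Why: Williamson O-alkylation of both phenoxides and SN2 esterification of the carboxylate proceed together, and K2CO3 is too weak to deprotonate the benzylic CH2, so no C-benzylation occurs and no stereocentre is formed.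

**Step 2**
Reactants: 3 icosanoic acid (arachidic acid)
Product: 4 icosanoyl chloride
Conditions: (COCl)2 (1.5 equiv), cat. DMF, CH2Cl2, 0 °C → rt; evaporate, use crude
Reagents that add atoms: oxalyl chloride, ClC(=O)C(=O)Cl
Why: Vilsmeier-catalysed acyl chloride formation is driven to completion by loss of gaseous by-products, and the chloride is used directly after evaporation.

**Step 3**
Reactants: 2 benzyl 2-[3,5-bis(benzyloxy)phenyl]acetate; 4 icosanoyl chloride
Product: 7 benzyl 2-[3,5-bis(benzyloxy)phenyl]-3-oxodocosanoate (racemic), via lithium ester enolate 5 (not isolated), via lithium β-keto ester enolate 6 (not isolated)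
Conditions: LiHMDS (2.1 equiv), THF, −78 °C, 45 min; then 4 (1.0 equiv) in THF, −78 → −20 °C; 1 M HCl quench
Reagents that add atoms: none
Why: Crossed Claisen condensation by C-acylation of a fully preformed lithium ester enolate, in which the second equivalent of base converts the more acidic β-keto ester into its enolate 6 and so pulls the reaction forward and suppresses double acylation; the new C2 stereocentre is racemic, labile and removed in step 4.

**Step 4**
Reactants: 7 benzyl 2-[3,5-bis(benzyloxy)phenyl]-3-oxodocosanoate
Product: 9 1-(3,5-dihydroxyphenyl)henicosan-2-one, via β-keto acid 8 (not isolated)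
Conditions: H2 (1 atm), 10% Pd/C, EtOAc/EtOH 1:1, rt, 8 h; filter (Celite), warm filtrate to 50 °C, 1 h
Reagents that add atoms: none
Why: Pd-catalysed hydrogenolysis cleaves the two aryl benzyl ethers and the benzyl ester, and the freed α-aryl β-keto acid decarboxylates through the usual cyclic six-membered transition state on gentle warming, while the non-conjugated ketone is not reduced at 1 atm; the product is achiral.

## Compound list

1 | (3,5-dihydroxyphenyl)acetic acid | OC(=O)Cc1cc(O)cc(O)c1 | starting material
2 | benzyl 2-[3,5-bis(benzyloxy)phenyl]acetate | O=C(OCc1ccccc1)Cc1cc(OCc2ccccc2)cc(OCc2ccccc2)c1 | intermediate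
3 | icosanoic acid | CCCCCCCCCCCCCCCCCCCC(=O)O | starting material
4 | icosanoyl chloride | CCCCCCCCCCCCCCCCCCCC(=O)Cl | intermediate
5 | lithium enolate of benzyl 2-[3,5-bis(benzyloxy)phenyl]acetate (not isolated) | [Li+].[O-]C(OCc1ccccc1)=Cc1cc(OCc2ccccc2)cc(OCc2ccccc2)c1 | intermediate
6 | lithium enolate of benzyl 2-[3,5-bis(benzyloxy)phenyl]-3-oxodocosanoate (not isolated) | CCCCCCCCCCCCCCCCCCCC([O-])=C(C(=O)OCc1ccccc1)c1cc(OCc2ccccc2)cc(OCc2ccccc2)c1.[Li+] | intermediate
7 | benzyl 2-[3,5-bis(benzyloxy)phenyl]-3-oxodocosanoate (racemic at C2) | CCCCCCCCCCCCCCCCCCCC(=O)C(C(=O)OCc1ccccc1)c1cc(OCc2ccccc2)cc(OCc2ccccc2)c1 | intermediate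
8 | 2-(3,5-dihydroxyphenyl)-3-oxodocosanoic acid (racemic at C2, not isolated) | CCCCCCCCCCCCCCCCCCCC(=O)C(C(=O)O)c1cc(O)cc(O)c1 | intermediate
9 | 1-(3,5-dihydroxyphenyl)henicosan-2-one | CCCCCCCCCCCCCCCCCCCC(=O)Cc1cc(O)cc(O)c1 | target

## Summary

Total step count: 4.
Longest linear sequence: 3 steps (steps 1, 3, 4; the branch through steps 2, 3, 4 is equally long).

## Steps most likely to fail, with fallbacks

**Step 3 (Claisen C-acylation).** The risks are O-acylation, double acylation, or ketene chemistry of the long-chain acyl chloride, which is also poorly soluble at −78 °C. The fallback is an aldol/oxidation detour that sets out from 4 and 2 and comes back at 7. Reduce 4 with LiAlH(OtBu)3 (THF, −78 °C) to icosanal F1. Add F1 to the lithium enolate 5 (from 2 with 1.1 equiv LiHMDS, THF, −78 °C) and quench with aqueous NH4Cl to obtain benzyl 2-[3,5-bis(benzyloxy)phenyl]-3-hydroxydocosanoate F2 as an inconsequential diastereomer mixture. Oxidise F2 with Dess–Martin periodinane (CH2Cl2, NaHCO3, rt) to 7.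

**Step 4 (global hydrogenolysis and decarboxylation).** The risks are a stalled or poisoned catalyst, incomplete debenzylation of the waxy substrate, or partial ketone reduction. The fallback is a non-reductive, stepwise end-game that sets out from 7 and comes back at 9. Ketonic hydrolysis of 7 with dilute NaOH (THF/EtOH/H2O, rt) followed by acidification with 1 M HCl gives 2-[3,5-bis(benzyloxy)phenyl]-3-oxodocosanoic acid F3, which is not isolated. On warming to 50 °C it loses CO2 to give 1-[3,5-bis(benzyloxy)phenyl]henicosan-2-one F4. Cleave both benzyl ethers of F4 with BCl3 and pentamethylbenzene as cation scavenger (CH2Cl2, −78 °C, MeOH quench) to reach 9.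

**Step 1 (threefold benzylation).** The risks are incomplete alkylation or ring C-benzylation of the electron-rich resorcinol. The fallback sets out from 1 and comes back at 2. Fischer esterification of 1 with benzyl alcohol (cat. TsOH, toluene, Dean–Stark) gives benzyl 2-(3,5-dihydroxyphenyl)acetate F5. A double Mitsunobu etherification of F5 with benzyl alcohol (PPh3, DIAD, THF, 0 °C → rt) then gives 2 under neutral conditions.

## Further compounds

F1 | step 3 | icosanal | CCCCCCCCCCCCCCCCCCCC=O
F2 | step 3 | benzyl 2-[3,5-bis(benzyloxy)phenyl]-3-hydroxydocosanoate (diastereomer mixture, racemic) | CCCCCCCCCCCCCCCCCCCC(O)C(C(=O)OCc1ccccc1)c1cc(OCc2ccccc2)cc(OCc2ccccc2)c1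
F3 | step 4 | 2-[3,5-bis(benzyloxy)phenyl]-3-oxodocosanoic acid (racemic, not isolated) | CCCCCCCCCCCCCCCCCCCC(=O)C(C(=O)O)c1cc(OCc2ccccc2)cc(OCc2ccccc2)c1
F4 | step 4 | 1-[3,5-bis(benzyloxy)phenyl]henicosan-2-one | CCCCCCCCCCCCCCCCCCCC(=O)Cc1cc(OCc2ccccc2)cc(OCc2ccccc2)c1
F5 | step 1 | benzyl 2-(3,5-dihydroxyphenyl)acetate | O=C(OCc1ccccc1)Cc1cc(O)cc(O)c1
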